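**Retrosynthetic overview**
- Tomentodione O ⇒ inverse-demand oxa-Diels–Alder of the exocyclic C8=C13 methylene of (3Z)-caryophylla-3,8(13)-dien-5-ol with 6-(3-methylbutylidene)syncarpic trione (dihydropyran ring; C8–O and C13–C1′ bonds).
- Alkylidene trione ⇒ Knoevenagel of 3-methylbutanal with syncarpic acid; syncarpic acid ⇒ [3+3] double Claisen of 3-methylbutan-2-one (C–C(O)–C dinucleophile) with dimethyl 2,2-dimethylmalonate (cyclohexanetrione ring).
- Both disconnections are run in one flask from four components: trione ring first, dihydropyran ring second.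
- Dienol ⇒ syn-elimination of (−)-caryophyllene oxide; the cyclobutane, the nine-membered ring and C1, C5, C9 are bought.
- Ring order: cyclobutane and cyclononene (chiral pool) → cyclohexanetrione → spiro-dihydropyran.

Assumption: commercial (−)-caryophyllene oxide is the (1R,4R,5R,9S) isomer; caryophyllane numbering is used (C13 = exocyclic CH2, C1′ = the CH that carries isobutyl), and LDA is bought as a solution.

**Step 1**
Reactants: 1 (−)-caryophyllene oxide, (1R,4R,5R,9S)-4,5-epoxycaryophyll-8(13)-ene
Product: 2 (1R,3Z,5R,9S)-caryophylla-3,8(13)-dien-5-ol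
Conditions: Et2Al–TMP (4 eq; from TMPH, n-BuLi, Et2AlCl), PhMe, 0 °C → rt; aq. Rochelle salt
Reagents that add atoms: none
Why: Aluminium-amide epoxide-to-allylic-alcohol isomerisation (Yamamoto–Nozaki type): the O-bound bulky amide removes, in a cyclic syn-elimination, a proton from the C4 substituent cis to H-5 (C3–H, not the 4-methyl), so the tertiary C4–O bond opens to the 3-en-5-ol; C1, C5 and C9 are untouched (5R kept) and the Z ring alkene is expected as the less strained cyclononene geometry.

**Step 2**
Reactants: 3 3-methylbutan-2-one; 4 dimethyl 2,2-dimethylmalonate; 5 3-methylbutanal; 2 (1R,3Z,5R,9S)-caryophylla-3,8(13)-dien-5-ol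
Product: 9 Tomentodione O, via diketo ester 6 (not isolated), via syncarpic acid 7 (not isolated), via alkylidene trione 8 (not isolated)
Conditions: 3 (1.5 eq), LDA (3.2 eq), 2-MeTHF, −78 °C; 4 (1.5 eq), −78 → 0 °C; LDA (1.8 eq), 0 → 40 °C; AcOH (8 eq), 0 °C; 5 (2.5 eq), 2 (1.0 eq), 80 °C, 16 h; chromatography
Reagents that add atoms: none
Why: Proposed new method: the kinetic CH3-side lithium enolate of 3 is acylated by the non-enolisable diester 4 (crossed Claisen) to the β-diketone enolate of 6, the extra LDA removes its only remaining acidic proton, the isopropyl γ-CH (Hauser–Harris 1,3-diketone dianion), and this carbanion closes 6-exo onto the second ester (Dieckmann) to lithium syncarpate 7, the first ring; after AcOH buffering the i-Pr2NH2OAc already in the flask catalyses Knoevenagel condensation of 7 with 5 to heterodiene 8, which the 1,1-disubstituted C8=C13 alkene of 2 traps in an inverse-demand oxa-Diels–Alder reaction (O to the more substituted C8), the second ring; the closest known reactions are γ-acylation of 1,3-diketone dianions to 1,3,5-triketones and the three-component Knoevenagel/hetero-Diels–Alder coupling of syncarpic acid, aldehydes and caryophyllene-type alkenes; stereocontrol is by substrate: 8S needs O delivery to the alkene face anti to C1 (conformer with H-9 eclipsing C=CH2) and 1′R needs the bulkier C9 side exo with isobutyl outside (isobutyl cis to C7), but the facial preference is not secured and up to four diastereomers are separated by chromatography; C1, C5, C9 and the 3Z alkene are spectators.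

**Compound list**
1 | (−)-caryophyllene oxide, (1R,4R,5R,9S)-4,5-epoxycaryophyll-8(13)-ene | C[C@@]12CC[C@@H]3[C@H](CC3(C)C)C(=C)CC[C@H]1O2 | starting material
2 | (1R,3Z,5R,9S)-caryophylla-3,8(13)-dien-5-ol | C/C1=C/C[C@@H]2[C@H](CC2(C)C)C(=C)CC[C@H]1O | intermediate
3 | 3-methylbutan-2-one | CC(=O)C(C)C | starting material
4 | dimethyl 2,2-dimethylmalonate | COC(=O)C(C)(C)C(=O)OC | starting material
5 | 3-methylbutanal (isovaleraldehyde) | CC(C)CC=O | starting material
6 | methyl 2,2,6-trimethyl-3,5-dioxoheptanoate | COC(=O)C(C)(C)C(=O)CC(=O)C(C)C | intermediate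
7 | syncarpic acid, 2,2,4,4-tetramethylcyclohexane-1,3,5-trione | CC1(C)C(=O)CC(=O)C(C)(C)C1=O | intermediate
8 | 2,2,4,4-tetramethyl-6-(3-methylbutylidene)cyclohexane-1,3,5-trione | CC(C)CC=C1C(=O)C(C)(C)C(=O)C(C)(C)C1=O | intermediate
9 | Tomentodione O, (1R,3Z,5R,8S,9S,1′R) spiro-dihydropyran adduct | C/C1=C/C[C@@H]2[C@H](CC2(C)C)[C@]2(CC[C@H]1O)C[C@@H](CC(C)C)C1=C(O2)C(C)(C)C(=O)C(C)(C)C1=O | target

**Totals and risks**
Total step count: 2. Longest linear sequence: 2 (1 → 2 → 9).

The route has only two steps, so step 2 is entered twice, once for each of its two independent failure points.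

Step 2, trione-forming stage. The γ-deprotonation of the tertiary C–H in the enolate of 6 may be slow, and unclosed 6 would itself condense with 5. The fallback changes the order of bond formation so that no dianion is needed. It sets out from 4: one equivalent of i-PrMgCl (THF, −40 °C) gives methyl 2,2,4-trimethyl-3-oxopentanoate F1. Acetylation at the methine with Ac2O/BF3·OEt2 gives methyl 2,2,4,4-tetramethyl-3,5-dioxohexanoate F2. In the one-pot operation F2 with LDA (1.1 eq) forms its only possible enolate (acetyl CH3), which closes onto the ester as an ordinary mono-anion Dieckmann reaction. This returns to the route at 7 in the flask, and AcOH, 5 and 2 then follow as written.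

Step 2, cycloaddition stage. Face selectivity at C8 and endo/exo selectivity can give up to four diastereomers, and the free allylic alcohol of 2 can ionise, add to 8 or steer the heterodiene to the wrong face. The fallback masks and enlarges the C5 substituent. It sets out from 2: TBSCl/imidazole (DMF) gives the 5-O-tert-butyldimethylsilyl ether of the dienol F3. F3 replaces 2 in the one-pot operation (a Lewis acid such as Yb(OTf)3 at lower temperature then becomes usable) and gives the 5-O-TBS ether of Tomentodione O F4. TBAF in THF returns to the route at 9.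

Step 1. Open-chain and large-ring trans-epoxides give E-allylic alcohols in this syn-elimination, so the trans ring alkene may form instead of the Z one; some 4(12)-exocyclic alcohol is also expected and is removed by chromatography. The fallback accepts the kinetic geometry and corrects it thermodynamically. It sets out from 1: the same elimination gives (1R,3E,5R,9S)-caryophylla-3,8(13)-dien-5-ol F5. Catalytic PhSSPh under irradiation (benzene, rt) isomerises the strained E-cyclononene by reversible thiyl-radical addition to the Z isomer, leaving the exocyclic alkene and C5 unchanged. This returns to the route at 2.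

**Further compounds**
F1 | step 2 | methyl 2,2,4-trimethyl-3-oxopentanoate | COC(=O)C(C)(C)C(=O)C(C)C
F2 | step 2 | methyl 2,2,4,4-tetramethyl-3,5-dioxohexanoate | CC(=O)C(C)(C)C(=O)C(C)(C)C(=O)OC
F3 | step 2 | (1R,3Z,5R,9S)-5-(tert-butyldimethylsilyloxy)caryophylla-3,8(13)-diene | C/C1=C/C[C@@H]2[C@H](CC2(C)C)C(=C)CC[C@H]1O[Si](C)(C)C(C)(C)C
F4 | step 2 | 5-O-tert-butyldimethylsilyl Tomentodione O | C/C1=C/C[C@@H]2[C@H](CC2(C)C)[C@]2(CC[C@H]1O[Si](C)(C)C(C)(C)C)C[C@@H](CC(C)C)C1=C(O2)C(C)(C)C(=O)C(C)(C)C1=O
F5 | step 1 | (1R,3E,5R,9S)-caryophylla-3,8(13)-dien-5-ol | C/C1=C\C[C@@H]2[C@H](CC2(C)C)C(=C)CC[C@H]1O
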